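## Retrosynthetic overview

- **Spiroketal, both rings last:** the target comes from the bis-TES ether of a phthalide-alkynediol by desilylation and gold-catalysed double hydroalkoxylation (5-exo plus 5-endo onto the same alkyne carbon). The spiro centre is thermodynamic (about 1:1); the spiro epimer forms in the same flask, interconverts with the target under the acid, and what is left after HPLC goes back into the equilibration.
- **Benzene and lactone rings in one operation:** the 5,7-dimethoxyphthalide comes from an acyclic (R)-γ-hydroxy-ynoate and 1,5-dimethoxycyclohexa-1,4-diene by Alder–Rickert benzannulation and lactonisation. No aromatic starting material is used.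
- **C3 stereocentre:** the ynoate comes from an aldehyde and methyl propiolate by Zn–ProPhenol alkynylation; the aldehyde comes from a terminal alkene by ozonolysis.
- **C16 chain with both carbinol centres:** a propyne-dianion linchpin joins (S)-1,2-epoxy-9-decene (from hydrolytic kinetic resolution) and (S)-propylene oxide.
- **Ring order:** arene and lactone together (step 5), then the two spiroketal rings together (step 6).

Assumption: the catalyst antipodes named in steps 1 and 4 are those expected from the usual selectivity models to give the (S)-epoxide and the (4R)-alcohol; the sense is checked on the first run (rotation of 2, Mosher ester of 11) and the mirror-image catalyst is used if it is opposite.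

## Route

**Step 1**
Reactants: 1 rac-2-(oct-7-en-1-yl)oxirane (1,2-epoxy-9-decene)
Product: 2 (2S)-2-(oct-7-en-1-yl)oxirane
Conditions: (S,S)-(salen)Co(III)OAc (0.5 mol %), H2O (0.55 equiv), neat, 0 °C → rt, 16 h; distil
Reagents that add atoms: none
Why: Jacobsen hydrolytic kinetic resolution, in which the catalyst hydrolyses the (R)-epoxide selectively (k_rel > 100 for unbranched terminal epoxides) and leaves the (S)-epoxide, the future spiroketal C2 centre, in >99% ee.

**Step 2**
Reactants: 3 propyne; 2 (2S)-2-(oct-7-en-1-yl)oxirane; 4 (2S)-2-methyloxirane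
Product: 8 (2S,8S)-2,8-bis(triethylsilyloxy)hexadec-15-en-4-yne, via 1,3-dilithiopropyne 5 (not isolated), via dilithium derivative of (5S)-tridec-12-en-1-yn-5-ol 6 (not isolated), via dilithium (2S,8S)-hexadec-15-en-4-yne-2,8-diolate 7 (not isolated)
Conditions: 3 (1.3 equiv), n-BuLi (2.6 equiv), TMEDA, THF/hexane, −78 → 0 °C; 2, −78 → −20 °C; DMPU, 4 (3 equiv), −20 °C → rt; TESCl (3.5 equiv), 0 °C → rt
Reagents that add atoms: chlorotriethylsilane (TESCl), CC[Si](Cl)(CC)CC
Why: Proposed new method: a one-pot propargyl-dianion linchpin coupling, in which the sp3 terminus of 5 is far more nucleophilic than its acetylide terminus and opens 2 at CH2 (SN2, the C–O bond of the stereocentre is untouched), the remaining lithium acetylide opens 4 at CH2 once DMPU is added, and both lithium alkoxides are silylated in the same flask; the closest known chemistry is the stepwise alkylation of 1,3-dilithiopropyne at carbon 3 and the acetylide–epoxide opening, and both carbinol centres (8S from 2, 2S from 4) are simply carried over.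

**Step 3**
Reactants: 8 (2S,8S)-2,8-bis(triethylsilyloxy)hexadec-15-en-4-yne
Product: 9 (8S,14S)-8,14-bis(triethylsilyloxy)pentadec-11-ynal
Conditions: O3, CH2Cl2, −78 °C (Sudan Red 7B end point); PPh3, −78 °C → rt
Reagents that add atoms: ozone, [O-][O+]=O
Why: Chemoselective ozonolysis with reductive work-up, in which the terminal alkene reacts far faster than the internal alkyne (indicator-controlled end point) and no stereocentre is touched.

**Step 4**
Reactants: 9 (8S,14S)-8,14-bis(triethylsilyloxy)pentadec-11-ynal; 10 methyl propiolate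
Product: 11 methyl (4R,11S,17S)-4-hydroxy-11,17-bis(triethylsilyloxy)octadeca-2,14-diynoate
Conditions: (S,S)-ProPhenol (10 mol %), Me2Zn (3 equiv), 10 (3 equiv), Ph3PO (20 mol %), toluene, 4 °C, 48 h; aq NH4Cl
Reagents that add atoms: none
Why: Trost Zn–ProPhenol asymmetric alkynylation, in which the dinuclear zinc catalyst delivers the zinc alkynylide of 10 to one face of the aldehyde and sets the (4R) carbinol (the future phthalide C3) under catalyst control, the remote silyl ether centres having no influence.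

**Step 5**
Reactants: 11 methyl (4R,11S,17S)-4-hydroxy-11,17-bis(triethylsilyloxy)octadeca-2,14-diynoate; 12 1,5-dimethoxycyclohexa-1,4-diene
Product: 16 (3R)-3-[(7S,13S)-7,13-bis(triethylsilyloxy)tetradec-10-yn-1-yl]-5,7-dimethoxy-2-benzofuran-1(3H)-one, via 1,3-dimethoxycyclohexa-1,3-diene 13 (not isolated), via methyl 3-[(1R,8S,14S)-1-hydroxy-8,14-bis(triethylsilyloxy)pentadec-11-yn-1-yl]-1,5-dimethoxybicyclo[2.2.2]octa-2,5-diene-2-carboxylate 14 (not isolated), via methyl 2-[(1R,8S,14S)-1-hydroxy-8,14-bis(triethylsilyloxy)pentadec-11-yn-1-yl]-4,6-dimethoxybenzoate 15 (not isolated)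
Conditions: 12 (5 equiv), dichloromaleic anhydride (1 mol %), neat, sealed tube, Ar, 150 → 180 °C, 12 h
Reagents that add atoms: none
Why: Alder–Rickert reaction, in which 12 conjugates in situ to 13, the doubly donor-activated C4 terminus of 13 bonds to the ynoate β-carbon (Danishefsky-type regiochemistry), adduct 14 extrudes ethene by retro-Diels–Alder to give benzoate 15, and 15 lactonises, so the arene and lactone rings form in one operation while the carbinol C–O bond (C3, R) is never broken.

**Step 6**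
Reactants: 16 (3R)-3-[(7S,13S)-7,13-bis(triethylsilyloxy)tetradec-10-yn-1-yl]-5,7-dimethoxy-2-benzofuran-1(3H)-one
Product: 20 (3R)-5,7-dimethoxy-3-{6-[(2S,5R,7S)-7-methyl-1,6-dioxaspiro[4.4]nonan-2-yl]hexyl}-2-benzofuran-1(3H)-one, via (3R)-3-[(7S,13S)-7,13-dihydroxytetradec-10-yn-1-yl]-5,7-dimethoxy-2-benzofuran-1(3H)-one 17 (not isolated), via (3R)-3-{6-[(2S,5Z)-5-[(3S)-3-hydroxybutylidene]oxolan-2-yl]hexyl}-5,7-dimethoxy-2-benzofuran-1(3H)-one 18 (not isolated), via (3R)-5,7-dimethoxy-3-{6-[(2S,5S,7S)-7-methyl-1,6-dioxaspiro[4.4]nonan-2-yl]hexyl}-2-benzofuran-1(3H)-one 19 (not isolated)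
Conditions: PPTS (0.2 equiv), MeOH/CH2Cl2 (1:4), rt, 2 h; AuCl (5 mol %), rt, 4 h; Et3N; semi-preparative HPLC (SiO2, hexane/EtOAc) takes off 20; the 19-rich remainder goes straight back into PPTS/CH2Cl2 (rt, back to about 1:1) and is separated again (two cycles)
Reagents that add atoms: none
Why: Acid-mediated desilylation followed by gold-catalysed double intramolecular hydroalkoxylation (alkynediol cycloisomerisation), in which the favoured closures (5-exo for one hydroxyl, 5-endo for the other) converge on the same alkyne carbon and give the [4.4] spiroketal with both carbinol centres retained; the oxocarbenium ion from 18 is trapped on either face, so the (5S) epimer 19 forms beside 20, the two interconvert through the ring-opened oxocarbenium ion under the acid (about 1:1, no anomeric bias), and pure 20 is obtained by HPLC while 19 is re-equilibrated.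

## Compound list

1 | rac-2-(oct-7-en-1-yl)oxirane (1,2-epoxy-9-decene) | C=CCCCCCCC1CO1 | starting material
2 | (2S)-2-(oct-7-en-1-yl)oxirane | C=CCCCCCC[C@H]1CO1 | intermediate
3 | propyne | CC#C | starting material
4 | (2S)-2-methyloxirane ((S)-propylene oxide) | C[C@H]1CO1 | starting material
5 | 1,3-dilithiopropyne | [Li]CC#C[Li] | intermediate
6 | dilithium derivative (C1-Li, O-Li) of (5S)-tridec-12-en-1-yn-5-ol | [Li]C#CCC[C@@H](O[Li])CCCCCCC=C | intermediate
7 | dilithium (2S,8S)-hexadec-15-en-4-yne-2,8-diolate | C[C@H](O[Li])CC#CCC[C@@H](O[Li])CCCCCCC=C | intermediate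
8 | (2S,8S)-2,8-bis(triethylsilyloxy)hexadec-15-en-4-yne | C[C@H](O[Si](CC)(CC)CC)CC#CCC[C@@H](O[Si](CC)(CC)CC)CCCCCCC=C | intermediate
9 | (8S,14S)-8,14-bis(triethylsilyloxy)pentadec-11-ynal | C[C@H](O[Si](CC)(CC)CC)CC#CCC[C@@H](O[Si](CC)(CC)CC)CCCCCCC=O | intermediate
10 | methyl propiolate (methyl prop-2-ynoate) | C#CC(=O)OC | starting material
11 | methyl (4R,11S,17S)-4-hydroxy-11,17-bis(triethylsilyloxy)octadeca-2,14-diynoate | C[C@H](O[Si](CC)(CC)CC)CC#CCC[C@@H](O[Si](CC)(CC)CC)CCCCCC[C@@H](O)C#CC(=O)OC | intermediate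
12 | 1,5-dimethoxycyclohexa-1,4-diene | COC1=CCC=C(OC)C1 | starting material
13 | 1,3-dimethoxycyclohexa-1,3-diene | COC1=CC(OC)=CCC1 | intermediate
14 | methyl 3-[(1R,8S,14S)-1-hydroxy-8,14-bis(triethylsilyloxy)pentadec-11-yn-1-yl]-1,5-dimethoxybicyclo[2.2.2]octa-2,5-diene-2-carboxylate (bridgehead diastereomers, transient) | COC(=O)C1=C([C@H](O)CCCCCC[C@H](O[Si](CC)(CC)CC)CCC#CC[C@H](C)O[Si](CC)(CC)CC)C2CCC1(OC)C=C2OC | intermediate
15 | methyl 2-[(1R,8S,14S)-1-hydroxy-8,14-bis(triethylsilyloxy)pentadec-11-yn-1-yl]-4,6-dimethoxybenzoate | COC(=O)c1c(OC)cc(OC)cc1[C@H](O)CCCCCC[C@H](O[Si](CC)(CC)CC)CCC#CC[C@H](C)O[Si](CC)(CC)CC | intermediate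
16 | (3R)-3-[(7S,13S)-7,13-bis(triethylsilyloxy)tetradec-10-yn-1-yl]-5,7-dimethoxy-2-benzofuran-1(3H)-one | COc1cc(OC)c2c(c1)[C@@H](CCCCCC[C@H](O[Si](CC)(CC)CC)CCC#CC[C@H](C)O[Si](CC)(CC)CC)OC2=O | intermediate
17 | (3R)-3-[(7S,13S)-7,13-dihydroxytetradec-10-yn-1-yl]-5,7-dimethoxy-2-benzofuran-1(3H)-one | COc1cc(OC)c2c(c1)[C@@H](CCCCCC[C@H](O)CCC#CC[C@H](C)O)OC2=O | intermediate
18 | (3R)-3-{6-[(2S,5Z)-5-[(3S)-3-hydroxybutylidene]oxolan-2-yl]hexyl}-5,7-dimethoxy-2-benzofuran-1(3H)-one | COc1cc(OC)c2c(c1)[C@@H](CCCCCC[C@H]1CC/C(=C/C[C@H](C)O)O1)OC2=O | intermediate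
19 | (3R)-5,7-dimethoxy-3-{6-[(2S,5S,7S)-7-methyl-1,6-dioxaspiro[4.4]nonan-2-yl]hexyl}-2-benzofuran-1(3H)-one (spiro epimer, formed in the flask in step 6 and equilibrated there with 20) | COc1cc(OC)c2c(c1)[C@@H](CCCCCC[C@H]1CC[C@]3(CC[C@H](C)O3)O1)OC2=O | intermediate
20 | (3R)-5,7-dimethoxy-3-{6-[(2S,5R,7S)-7-methyl-1,6-dioxaspiro[4.4]nonan-2-yl]hexyl}-2-benzofuran-1(3H)-one | COc1cc(OC)c2c(c1)[C@@H](CCCCCC[C@H]1CC[C@@]3(CC[C@H](C)O3)O1)OC2=O | target

## Step count and risks

Total steps: 6. Longest linear sequence: 6 (1 → 2 → 8 → 9 → 11 → 16 → 20); all other building blocks (3, 4, 10, 12) are bought.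

The three steps most likely to fail are steps 2, 5 and 4.

**Step 2 (one-pot dianion linchpin with in-flask silylation).** The risks are incomplete dilithiation, a sluggish second epoxide opening and a messy trapping. The fallback sets out from 2 and comes back at 8, making one bond at a time with a silyl-blocked propargyl anion. Lithiated 1-(trimethylsilyl)propyne (n-BuLi, THF, −78 °C, BF3·OEt2) opens 2 to give (5S)-1-(trimethylsilyl)tridec-12-en-1-yn-5-ol F1. K2CO3/MeOH then gives (5S)-tridec-12-en-1-yn-5-ol F2. Its dianion (2.2 equiv n-BuLi) with BF3·OEt2 and 4 at −78 °C gives (2S,8S)-hexadec-15-en-4-yne-2,8-diol F3. TESCl/imidazole in DMF returns to 8.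

**Step 5 (Alder–Rickert at 180 °C).** The risks are poor in-situ conjugation of 12, thermal loss of the hydroxy-ynoate and some cycloaddition at the unactivated internal alkyne. The fallback sets out from 11 and comes back at 16; it builds the arene at lower temperature with an acyclic vinylketene acetal and aromatises by elimination instead of ethene extrusion. 1,3-Dimethoxy-1-(trimethylsilyloxy)buta-1,3-diene F6 (from methyl (E)-3-methoxybut-2-enoate, LDA, TMSCl) reacts with 11 in toluene at 80–110 °C with the same regiochemistry. If the ketal carbon loses silanol, 16 forms directly. If it loses methanol, work-up gives (3R)-3-[(7S,13S)-7,13-bis(triethylsilyloxy)tetradec-10-yn-1-yl]-7-hydroxy-5-methoxy-2-benzofuran-1(3H)-one F7, which MeI/K2CO3 in acetone converts into 16.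

**Step 4 (enantioselectivity on an unbranched aliphatic aldehyde).** The C4 epimer is a remote diastereomer that cannot be removed later, so selectivity here fixes the final purity at C3. The fallback sets out from 9 and comes back at 11, separating C–C bond formation from stereocontrol. Lithium methyl propiolate (10, LiHMDS, THF, −90 °C) adds to 9 to give methyl (4RS,11S,17S)-4-hydroxy-11,17-bis(triethylsilyloxy)octadeca-2,14-diynoate F4. Dess–Martin oxidation gives methyl (11S,17S)-4-oxo-11,17-bis(triethylsilyloxy)octadeca-2,14-diynoate F5. Midland reduction with (R)-Alpine-Borane (neat, rt), a known reaction of 4-oxo-2-ynoates, gives 11.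

## Further compounds

F1 | step 2 | (5S)-1-(trimethylsilyl)tridec-12-en-1-yn-5-ol | C[Si](C)(C)C#CCC[C@@H](O)CCCCCCC=C
F2 | step 2 | (5S)-tridec-12-en-1-yn-5-ol | C#CCC[C@@H](O)CCCCCCC=C
F3 | step 2 | (2S,8S)-hexadec-15-en-4-yne-2,8-diol | C[C@H](O)CC#CCC[C@@H](O)CCCCCCC=C
F4 | step 4 | methyl (4RS,11S,17S)-4-hydroxy-11,17-bis(triethylsilyloxy)octadeca-2,14-diynoate (C4 epimer mixture) | C[C@H](O[Si](CC)(CC)CC)CC#CCC[C@@H](O[Si](CC)(CC)CC)CCCCCCC(O)C#CC(=O)OC
F5 | step 4 | methyl (11S,17S)-4-oxo-11,17-bis(triethylsilyloxy)octadeca-2,14-diynoate | C[C@H](O[Si](CC)(CC)CC)CC#CCC[C@@H](O[Si](CC)(CC)CC)CCCCCCC(=O)C#CC(=O)OC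
F6 | step 5 | 1,3-dimethoxy-1-(trimethylsilyloxy)buta-1,3-diene (E/Z mixture) | COC(=C)C=C(OC)O[Si](C)(C)C
F7 | step 5 | (3R)-3-[(7S,13S)-7,13-bis(triethylsilyloxy)tetradec-10-yn-1-yl]-7-hydroxy-5-methoxy-2-benzofuran-1(3H)-one | COc1cc(O)c2c(c1)[C@@H](CCCCCC[C@H](O[Si](CC)(CC)CC)CCC#CC[C@H](C)O[Si](CC)(CC)CC)OC2=O
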